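A direct plan would take the C2–C3 bond from a succinic diester: Stobbe condensation with a benzyl-protected 4-hydroxybenzaldehyde, ester reduction and lactonisation, aldol addition of a second aldehyde, elimination and hydrogenation to the cis-lactone A1.
It would then open A1 to the diol, re-protect the phenols, oxidise to the meso dialdehyde A2, add the aryllithium A3 at both ends, oxidise the two carbinols and remove six benzyl ethers.
First weakness, the nine-step linear run-up to A2: a C4 chain with two benzyl groups, still without either aryl ketone, would cost two thirds of the route.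
Second weakness, the hydrogenation that sets the cis stereochemistry of A1 would also strip the benzyl ethers, which must be put back, and C1/C4 would travel ester, alcohol, aldehyde, carbinol, ketone: protecting-group and redox traffic that builds nothing.
Third weakness, the two-directional addition of the strongly basic A3 to crude A2: this doubly α-branched, enolisable 1,4-dialdehyde holds the only record of the meso configuration, so epimerisation and lactol formation would threaten late in the sequence.

**Retrosynthetic overview**
The target is the mirror-symmetric α,α′-dimer of davidigenin: two 1-(2,4-dihydroxyphenyl)-3-(4-hydroxyphenyl)propan-1-one halves joined at C2–C3 of the butane-1,4-dione chain, each of these carbons carrying one 4-hydroxybenzyl and one 2,4-dihydroxybenzoyl group.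
The only key disconnection is C2–C3, made by oxidative homocoupling of two molecules of the enolate of one protected dihydrochalcone (a biomimetic dimerisation), so the key step doubles the skeleton in one operation.
No ring is formed anywhere: the two resorcinol rings and the two phenol rings arrive intact in the two starting materials, which are joined beforehand by one aldol condensation and one C=C hydrogenation.
Both ketones are at the right oxidation level from the first step, and the arylmethyl ethers (benzyl on the resorcinol rings, 4-methoxybenzyl on the phenol rings, chosen as the more crystalline ether) are bought in and removed once, so the run-up, the redox traffic, the re-protection and the dialdehyde all vanish.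
C2 and C3, both α to aryl ketones, are set as a pair right after the coupling by reversible enolisation with crystallisation of the meso form; this crystallisation is the main uncertainty of the route, and afterwards the centres meet neither acid nor base.

Key step: step 3

Remark: the target is read as the meso (2R,3S) diastereomer, since C2 and C3 of the constitutionally symmetric chain carry opposite CIP descriptors; 1 and 2 are taken as catalogue compounds.

**Step 1**
Reactants: 1 1-[2,4-bis(benzyloxy)phenyl]ethan-1-one; 2 4-[(4-methoxybenzyl)oxy]benzaldehyde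
Product: 4 (E)-1-[2,4-bis(benzyloxy)phenyl]-3-{4-[(4-methoxybenzyl)oxy]phenyl}prop-2-en-1-one, via aldol adduct 3 (not isolated)
Conditions: KOH (3 equiv, 50% aq), EtOH–THF 2:1, rt, 16 h
Reagents that add atoms: none
Why: Claisen–Schmidt condensation, in which the methyl ketone enolate adds to the non-enolisable aldehyde and aldol 3 loses water by E1cB to the conjugated E-enone, while the arylmethyl ethers are inert to hydroxide and no stereocentre is formed.

**Step 2**
Reactants: 4 (E)-1-[2,4-bis(benzyloxy)phenyl]-3-{4-[(4-methoxybenzyl)oxy]phenyl}prop-2-en-1-one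
Product: 5 1-[2,4-bis(benzyloxy)phenyl]-3-{4-[(4-methoxybenzyl)oxy]phenyl}propan-1-one
Conditions: H2 (4 bar), RhCl(PPh3)3 (3 mol %), THF–EtOH 1:1, 40 °C
Reagents that add atoms: none
Why: Homogeneous hydrogenation with RhCl(PPh3)3 should reduce the unhindered trans-disubstituted enone C=C and touch neither the aryl ketone nor the benzyl and 4-methoxybenzyl ethers, which heterogeneous palladium would cleave; no stereocentre is formed.

**Step 3**
Reactants: 5 1-[2,4-bis(benzyloxy)phenyl]-3-{4-[(4-methoxybenzyl)oxy]phenyl}propan-1-one; 5 1-[2,4-bis(benzyloxy)phenyl]-3-{4-[(4-methoxybenzyl)oxy]phenyl}propan-1-one (second molecule of the same ketone)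
Product: 7 1,4-bis[2,4-bis(benzyloxy)phenyl]-2,3-bis{4-[(4-methoxybenzyl)oxy]benzyl}butane-1,4-dione as a mixture of the meso form plus the racemic pair, via lithium Z-enolate 6 (not isolated)
Conditions: LiN(SiMe3)2 (1.05 equiv per mole of 5), THF, −78 °C, 45 min; CuCl2 (1.1 equiv per mole of 5, anhydrous) in DMF, −78 °C to rt; aq NH4Cl–NH3 work-up
Reagents that add atoms: none
Why: Two molecules of 5 are converted into the lithium (Z)-enolate 6, each enolate gives up one electron to divalent copper (inner-sphere, through a copper enolate), and the two resulting α-keto radical equivalents join at carbon, so the C2–C3 bond that links the two davidigenin halves is made in one operation from a precursor of half the size while the copper leaves in its monovalent state as CuCl. The closest known reaction type is the CuCl2-mediated oxidative dimerisation of lithium enolates of aryl alkyl ketones to 2,3-disubstituted 1,4-diketones. No ring is closed. C2 and C3 are created together without a kinetic preference that could be relied on, and since both are α to an aryl ketone they are left as a meso/racemic mixture on purpose and set as a pair in step 4. The selectivity the step needs is C–C over C–O coupling, over α-chlorination and over dehydrogenation to enone 4; the carbon-centred spin density of an aryl ketone enolate, addition of the oxidant at −78 °C in DMF and the absence of free phenols should secure it. Regiochemistry is not at issue because C2 is the only enolisable position of 5.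

**Step 4**
Reactants: 7 1,4-bis[2,4-bis(benzyloxy)phenyl]-2,3-bis{4-[(4-methoxybenzyl)oxy]benzyl}butane-1,4-dione (mixture)
Product: 9 meso-(2R,3S)-1,4-bis[2,4-bis(benzyloxy)phenyl]-2,3-bis{4-[(4-methoxybenzyl)oxy]benzyl}butane-1,4-dione, via sodium enolate 8 (not isolated)
Conditions: NaOEt (0.1 equiv), EtOH–toluene 5:1, argon, 50 °C, then slow cooling to 20 °C as a seeded slurry; filtration, cold EtOH wash
Reagents that add atoms: none
Why: Crystallisation-induced diastereomer transformation, in which ethoxide interconverts the meso form and the racemic pair through enolate 8 at the two acidic α-CH centres, and the meso diketone (centrosymmetric in its anti conformation and expected to be the higher-melting, less soluble isomer) should crystallise and drain the equilibrium, which sets C2 and C3 as a pair.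

**Step 5**
Reactants: 9 meso-(2R,3S)-1,4-bis[2,4-bis(benzyloxy)phenyl]-2,3-bis{4-[(4-methoxybenzyl)oxy]benzyl}butane-1,4-dione
Product: 10 meso-(2R,3S)-1,4-bis(2,4-dihydroxyphenyl)-2,3-bis(4-hydroxybenzyl)butane-1,4-dione (target)
Conditions: H2 (1 atm), 10% Pd/C, THF–MeOH 1:1, rt; filtration through Celite, crystallisation from aq MeOH
Reagents that add atoms: none
Why: Neutral hydrogenolysis over palladium should cleave the four benzyl and two 4-methoxybenzyl aryl ethers without acid (Paal–Knorr furan closure) or base (epimerisation), so C2 and C3 keep the meso configuration, and the aryl ketones, vinylogous acids once their ortho and para phenols are free, should resist reduction at 1 atm.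

**Compound list**
1 | 1-[2,4-bis(benzyloxy)phenyl]ethan-1-one | CC(=O)c1ccc(OCc2ccccc2)cc1OCc1ccccc1 | starting material
2 | 4-[(4-methoxybenzyl)oxy]benzaldehyde | O=Cc1ccc(OCc2ccc(OC)cc2)cc1 | starting material
3 | rac-1-[2,4-bis(benzyloxy)phenyl]-3-hydroxy-3-{4-[(4-methoxybenzyl)oxy]phenyl}propan-1-one (aldol adduct) | O=C(CC(O)c1ccc(OCc2ccc(OC)cc2)cc1)c1ccc(OCc2ccccc2)cc1OCc1ccccc1 | intermediate (not isolated)
4 | (E)-1-[2,4-bis(benzyloxy)phenyl]-3-{4-[(4-methoxybenzyl)oxy]phenyl}prop-2-en-1-one | O=C(/C=C/c1ccc(OCc2ccc(OC)cc2)cc1)c1ccc(OCc2ccccc2)cc1OCc1ccccc1 | intermediate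
5 | 1-[2,4-bis(benzyloxy)phenyl]-3-{4-[(4-methoxybenzyl)oxy]phenyl}propan-1-one | O=C(CCc1ccc(OCc2ccc(OC)cc2)cc1)c1ccc(OCc2ccccc2)cc1OCc1ccccc1 | intermediate
6 | lithium (Z)-enolate of 5 | [Li+].[O-]/C(=C\Cc1ccc(OCc2ccc(OC)cc2)cc1)c1ccc(OCc2ccccc2)cc1OCc1ccccc1 | intermediate (not isolated)
7 | 1,4-bis[2,4-bis(benzyloxy)phenyl]-2,3-bis{4-[(4-methoxybenzyl)oxy]benzyl}butane-1,4-dione (mixture of meso form and racemic pair) | O=C(c1ccc(OCc2ccccc2)cc1OCc1ccccc1)C(Cc1ccc(OCc2ccc(OC)cc2)cc1)C(Cc1ccc(OCc2ccc(OC)cc2)cc1)C(=O)c1ccc(OCc2ccccc2)cc1OCc1ccccc1 | intermediate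
8 | sodium enolate of 7 (C2 planar) | [Na+].[O-]C(=C(Cc1ccc(OCc2ccc(OC)cc2)cc1)C(Cc1ccc(OCc2ccc(OC)cc2)cc1)C(=O)c1ccc(OCc2ccccc2)cc1OCc1ccccc1)c1ccc(OCc2ccccc2)cc1OCc1ccccc1 | intermediate (not isolated)
9 | meso-(2R,3S)-1,4-bis[2,4-bis(benzyloxy)phenyl]-2,3-bis{4-[(4-methoxybenzyl)oxy]benzyl}butane-1,4-dione | O=C(c1ccc(OCc2ccccc2)cc1OCc1ccccc1)[C@@H](Cc1ccc(OCc2ccc(OC)cc2)cc1)[C@@H](Cc1ccc(OCc2ccc(OC)cc2)cc1)C(=O)c1ccc(OCc2ccccc2)cc1OCc1ccccc1 | intermediate
10 | meso-(2R,3S)-1,4-bis(2,4-dihydroxyphenyl)-2,3-bis(4-hydroxybenzyl)butane-1,4-dione | O=C(c1ccc(O)cc1O)[C@@H](Cc1ccc(O)cc1)[C@@H](Cc1ccc(O)cc1)C(=O)c1ccc(O)cc1O | target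

Total step count: 5
Longest linear sequence: 5 steps (1 or 2 to 10)

**Steps most likely to fail**

Step 3. The enolate may be diverted into α-chlorination by ligand transfer or into dehydrogenation back to the enone, or the two hindered secondary carbons may couple so slowly that proton transfer simply returns 5. Fallback: from 5, a polar two-component coupling replaces the oxidative one. One half of 5 is converted into its enolate 6 and brominated at C2 by inverse addition to N-bromosuccinimide (THF, −78 °C), which avoids free acid near the 4-methoxybenzyl ether and should give rac-2-bromo-1-[2,4-bis(benzyloxy)phenyl]-3-{4-[(4-methoxybenzyl)oxy]phenyl}propan-1-one F1. The lithium enolate 6 made from the other half is then alkylated with F1 (THF–DMPU, −78 to 0 °C, SN2 at the activated α-carbon), which comes back to the route at 7.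

Step 4. Selective nucleation of the meso form may fail (oiling out or co-crystallisation), so that the equilibrium is not drained. Fallback: from 7, flash chromatography separates 9 from the racemic diastereomer rac-(2S,3S)-1,4-bis[2,4-bis(benzyloxy)phenyl]-2,3-bis{4-[(4-methoxybenzyl)oxy]benzyl}butane-1,4-dione F2. F2 is re-equilibrated in solution (NaOEt cat., THF–EtOH, rt) to the mixture 7 and recycled, so that the material comes back to the route at 9.

Step 5. A benzylic ketone may be over-reduced to the carbinol and then the methylene before the last ether has fallen, or cleavage may stall at partly protected stages. Fallback: from 9, the ethers are cleaved without hydrogen by BCl3 and pentamethylbenzene (cation scavenger) in CH2Cl2 at −78 °C, with a cold MeOH quench. This leads directly to 10 and makes no new compound (F0).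

**Further compounds**
F1 | step 3 | rac-2-bromo-1-[2,4-bis(benzyloxy)phenyl]-3-{4-[(4-methoxybenzyl)oxy]phenyl}propan-1-one | O=C(C(Br)Cc1ccc(OCc2ccc(OC)cc2)cc1)c1ccc(OCc2ccccc2)cc1OCc1ccccc1
F2 | step 4 | rac-(2S,3S)-1,4-bis[2,4-bis(benzyloxy)phenyl]-2,3-bis{4-[(4-methoxybenzyl)oxy]benzyl}butane-1,4-dione (one enantiomer drawn) | O=C(c1ccc(OCc2ccccc2)cc1OCc1ccccc1)[C@@H](Cc1ccc(OCc2ccc(OC)cc2)cc1)[C@H](Cc1ccc(OCc2ccc(OC)cc2)cc1)C(=O)c1ccc(OCc2ccccc2)cc1OCc1ccccc1
F0 | step 5 | none | none
A1 | direct plan | rac-(3R,4S)-3,4-bis(4-hydroxybenzyl)dihydrofuran-2(3H)-one, cis (one enantiomer drawn) | O=C1OC[C@@H](Cc2ccc(O)cc2)[C@H]1Cc1ccc(O)cc1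
A2 | direct plan | meso-(2R,3S)-2,3-bis[4-(benzyloxy)benzyl]butanedial | O=C[C@@H](Cc1ccc(OCc2ccccc2)cc1)[C@@H](Cc1ccc(OCc2ccccc2)cc1)C=O
A3 | direct plan | [2,4-bis(benzyloxy)phenyl]lithium | [Li]c1ccc(OCc2ccccc2)cc1OCc1ccccc1
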